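**Strategy.** Everything rests on opening the C1–C2 bond of ring B, the six-membered carbocycle of the hexahydronaphthalene that carries the exocyclic alkene. Its skipped diene (exocyclic C=C2, C1H2, C4a=C8a) is the retron of an alkyne–alkene ene reaction. A gold-catalysed cycloisomerisation of a 1,6-enyne therefore closes ring B as the final ring, puts the tetrasubstituted alkene at the ring fusion and fixes the Z alkene by anti addition, all in one operation. The precursor is an internal alkyne that ties the finished 1,2-dioxane ester, built from (S)-linalool by oxetane perhydrolysis, to a 2,2-dimethyl-6-methylidenecyclohexyl unit.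

Key step: step 16

Assumption: (S)-(+)-linalool of high enantiomeric purity is taken as a commercial starting material, and alkyne 8 is used as the racemate because its only stereocentre becomes sp2 in step 16.

**Route**

Step 1
Reactants: 1 3-methylcyclohex-2-en-1-one
Product: 3 (±)-3,3-dimethyl-2-(prop-2-en-1-yl)cyclohexan-1-one, via lithium enolate 2 (not isolated)
Conditions: Me2CuLi (from MeLi, CuI), Et2O, 0 °C; then allyl bromide, HMPA, THF, 0 °C → rt
Reagents that add atoms: lithium dimethylcuprate [Li+].C[Cu-]C; allyl bromide C=CCBr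
Why: Cuprate conjugate addition to the β-methyl enone should create the quaternary carbon and a regiodefined enolate that is allylated in the same flask (conjugate addition–enolate alkylation); the new stereocentre forms as a racemate and is erased in step 16.

Step 2
Reactants: 3 (±)-3,3-dimethyl-2-(prop-2-en-1-yl)cyclohexan-1-one
Product: 4 (±)-1,1-dimethyl-3-methylidene-2-(prop-2-en-1-yl)cyclohexane
Conditions: Ph3PCH3Br, KOtBu, toluene, 90 °C
Reagents that add atoms: methyltriphenylphosphonium bromide C[P+](c1ccccc1)(c1ccccc1)c1ccccc1.[Br-]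
Why: Wittig methylenation with the ylide at elevated temperature should convert the hindered ketone into the exocyclic methylidene; no stereocentre is created.

Step 3
Reactants: 4 (±)-1,1-dimethyl-3-methylidene-2-(prop-2-en-1-yl)cyclohexane
Product: 6 (±)-3-(2,2-dimethyl-6-methylidenecyclohexyl)propan-1-ol, via alkylborane 5 (not isolated)
Conditions: 9-BBN (1.05 equiv), THF, 0 °C → rt; then NaOH, H2O2, 0 °C
Reagents that add atoms: hydrogen peroxide OO
Why: Anti-Markovnikov hydroboration–oxidation should hydrate only the allyl group, because 9-BBN adds to a monosubstituted alkene far faster than to the hindered 1,1-disubstituted methylidene.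

Step 4
Reactants: 6 (±)-3-(2,2-dimethyl-6-methylidenecyclohexyl)propan-1-ol
Product: 7 (±)-3-(2,2-dimethyl-6-methylidenecyclohexyl)propanal
Conditions: Dess–Martin periodinane, CH2Cl2, rt
Reagents that add atoms: none
Why: Dess–Martin oxidation should give the aldehyde under neutral conditions that leave the exocyclic alkene untouched; no stereocentre is affected.

Step 5
Reactants: 7 (±)-3-(2,2-dimethyl-6-methylidenecyclohexyl)propanal
Product: 8 (±)-2-(but-3-yn-1-yl)-1,1-dimethyl-3-methylidenecyclohexane
Conditions: dimethyl (1-diazo-2-oxopropyl)phosphonate, K2CO3, MeOH, 0 °C → rt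
Reagents that add atoms: dimethyl (1-diazo-2-oxopropyl)phosphonate CC(=O)C(=[N+]=[N-])P(=O)(OC)OC
Why: Seyferth–Gilbert homologation with the Ohira–Bestmann reagent should turn the aldehyde into the terminal alkyne by olefination with the diazomethylphosphonate anion and 1,2-shift in the alkylidene carbene, under conditions mild enough for the methylidene group.

Step 6
Reactants: 9 (S)-(+)-linalool [(3S)-3,7-dimethylocta-1,6-dien-3-ol]
Product: 11 (3S)-3,7-dimethyloct-6-ene-1,3-diol, via alkylborane 10 (not isolated)
Conditions: 9-BBN, THF, 0 °C → rt; then NaOH, H2O2, 0 °C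
Reagents that add atoms: hydrogen peroxide OO
Why: Hydroboration–oxidation with 9-BBN should select the vinyl group over the trisubstituted alkene and leave the tertiary carbinol stereocentre of linalool untouched.

Step 7
Reactants: 11 (3S)-3,7-dimethyloct-6-ene-1,3-diol
Product: 13 (2S)-2-methyl-2-(4-methylpent-3-en-1-yl)oxetane, via monotosylate 12 (not isolated)
Conditions: n-BuLi (1.0 equiv), THF, 0 °C; TsCl (1.0 equiv); then n-BuLi (1.0 equiv), 0 → 60 °C
Reagents that add atoms: none
Why: Selective tosylation of the primary alkoxide followed by intramolecular Williamson etherification (4-exo-tet) by the tertiary alkoxide should close the oxetane with retention, since the C–O bond at the stereocentre is never broken.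

Step 8
Reactants: 13 (2S)-2-methyl-2-(4-methylpent-3-en-1-yl)oxetane
Product: 14 3-[(2S)-2-methyloxetan-2-yl]propanal
Conditions: O3, acetone/H2O (95:5), 0 °C
Reagents that add atoms: ozone [O-][O+]=O
Why: Ozonolysis in a wet solvent, where water intercepts the carbonyl oxide, should deliver the aldehyde directly without a reductant and without touching the oxetane or its stereocentre.

Step 9
Reactants: 14 3-[(2S)-2-methyloxetan-2-yl]propanal
Product: 15 (3R,4R)-3-methyl-6-[(2S)-2-methyloxetan-2-yl]hex-1-en-4-ol
Conditions: (Z)-crotyl-B(Ipc)2 [cis-but-2-ene, n-BuLi, KOtBu, (−)-Ipc2BOMe, BF3·OEt2], THF, −78 °C; then NaOH, H2O2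
Reagents that add atoms: (Z)-crotyldiisopinocampheylborane C/C=C\CB([C@@H]1C[C@@H]2C[C@@H](C2(C)C)[C@H]1C)[C@@H]1C[C@@H]2C[C@@H](C2(C)C)[C@H]1C
Why: Brown asymmetric crotylboration through a closed chair (Zimmerman–Traxler) transition state should set both new stereocentres under reagent control, the Z-crotyl geometry giving the syn relationship and the isopinocampheyl groups of the (+)-α-pinene series directing attack to the Si face of the aldehyde, hence (3R,4R).

Step 10
Reactants: 15 (3R,4R)-3-methyl-6-[(2S)-2-methyloxetan-2-yl]hex-1-en-4-ol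
Product: 16 (3R,4R)-3-methyl-6-[(2S)-2-methyloxetan-2-yl]hex-1-en-4-yl methanesulfonate
Conditions: MsCl, Et3N, CH2Cl2, 0 °C
Reagents that add atoms: methanesulfonyl chloride CS(=O)(=O)Cl
Why: Mesylation on oxygen proceeds with retention and installs the leaving group for the later peroxide ring closure, and the oxetane should survive MsCl/Et3N at 0 °C.

Step 11
Reactants: 16 (3R,4R)-3-methyl-6-[(2S)-2-methyloxetan-2-yl]hex-1-en-4-yl methanesulfonate
Product: 17 (3R,4R,7R)-7-hydroperoxy-9-hydroxy-3,7-dimethylnon-1-en-4-yl methanesulfonate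
Conditions: H2O2 (anhydrous, in Et2O, excess), TMSOTf (0.2 equiv), Et2O, −78 → 0 °C
Reagents that add atoms: hydrogen peroxide OO
Why: Lewis-acid-promoted perhydrolysis of the oxetane should occur at the tertiary carbon with inversion (SN2-like displacement on the activated ether), which converts the linalool-derived centre into the tertiary hydroperoxide with the configuration needed for C6 of the dioxane, while the mesylate and vinyl group stay intact.

Step 12
Reactants: 17 (3R,4R,7R)-7-hydroperoxy-9-hydroxy-3,7-dimethylnon-1-en-4-yl methanesulfonate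
Product: 18 2-[(3R,6S)-6-[(2R)-but-3-en-2-yl]-3-methyl-1,2-dioxan-3-yl]ethan-1-ol
Conditions: KOtBu (1.05 equiv), 18-crown-6, THF, 0 °C
Reagents that add atoms: none
Why: Intramolecular SN2 displacement (6-exo-tet) of the secondary mesylate by the peroxy anion, which forms selectively because the hydroperoxide is far more acidic than the alcohol, should close the 1,2-dioxane with inversion at the ring CH carbon, placing the butenyl and hydroxyethyl groups cis.

Step 13
Reactants: 18 2-[(3R,6S)-6-[(2R)-but-3-en-2-yl]-3-methyl-1,2-dioxan-3-yl]ethan-1-ol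
Product: 20 (2S)-2-[(3S,6R)-6-(2-hydroxyethyl)-6-methyl-1,2-dioxan-3-yl]propanoic acid, via aldehyde 19 (not isolated)
Conditions: O3, MeCN/H2O (9:1), 0 °C; then NaClO2, NaH2PO4, 0 °C → rt
Reagents that add atoms: ozone [O-][O+]=O; sodium chlorite [Na+].[O-]Cl=O
Why: Ozonolysis of the only alkene in wet acetonitrile followed by Pinnick oxidation in the same flask should give the acid under buffered conditions that neither epimerise the α-stereocentre nor cleave the dialkyl peroxide.

Step 14
Reactants: 20 (2S)-2-[(3S,6R)-6-(2-hydroxyethyl)-6-methyl-1,2-dioxan-3-yl]propanoic acid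
Product: 21 methyl (2S)-2-[(3S,6R)-6-(2-hydroxyethyl)-6-methyl-1,2-dioxan-3-yl]propanoate
Conditions: TMSCHN2, MeOH/toluene, 0 °C
Reagents that add atoms: (trimethylsilyl)diazomethane C[Si](C)(C)C=[N+]=[N-]
Why: Methyl esterification with (trimethylsilyl)diazomethane is selective for the acid over the primary alcohol and needs no base, so no stereocentre is at risk.

Step 15
Reactants: 21 methyl (2S)-2-[(3S,6R)-6-(2-hydroxyethyl)-6-methyl-1,2-dioxan-3-yl]propanoate; 8 (±)-2-(but-3-yn-1-yl)-1,1-dimethyl-3-methylidenecyclohexane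
Product: 24 methyl (2S)-2-[(3S,6S)-6-[6-(2,2-dimethyl-6-methylidenecyclohexyl)hex-3-yn-1-yl]-6-methyl-1,2-dioxan-3-yl]propanoate, via triflate 22 (not isolated), via lithium acetylide 23 (not isolated)
Conditions: Tf2O, 2,6-lutidine, CH2Cl2, −78 °C; then 23 [8, n-BuLi, THF, −78 °C], DMPU, −78 → −20 °C
Reagents that add atoms: none
Why: SN2 alkylation of a lithium acetylide by a primary triflate is fast at −78 °C, where the weakly basic acetylide should neither add to the α-branched methyl ester nor attack the hindered O–O bond; no stereocentre is touched and 24 is expected as an equimolar pair of epimers at the cyclohexane carbon.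

Step 16
Reactants: 24 methyl (2S)-2-[(3S,6S)-6-[6-(2,2-dimethyl-6-methylidenecyclohexyl)hex-3-yn-1-yl]-6-methyl-1,2-dioxan-3-yl]propanoate
Product: 25 methyl (2S)-2-[(3S,6S)-6-{(3Z)-3-[5,5-dimethyl-3,4,5,6,7,8-hexahydronaphthalen-2(1H)-ylidene]propyl}-6-methyl-1,2-dioxan-3-yl]propanoate
Conditions: [(t-Bu)2(2-biphenylyl)P]Au(NCMe)SbF6 (5 mol%), CH2Cl2, 0 °C → rt
Reagents that add atoms: none
Why: The cationic monovalent-gold complex binds the alkyne and the exocyclic methylidene of ring A attacks it through its CH2 terminus anti to gold (Markovnikov, charge on the ring carbon), forming the C1–C2 bond of ring B and a tertiary cation (cyclopropyl gold carbene) at C8a; loss of the adjacent tertiary proton at C4a gives the C4a=C8a alkene and protodeauration of the alkenyl-gold with retention releases 25. The closest known reaction type is the gold- or PtCl2-catalysed cycloisomerisation of 1,6-enynes to 1,4-dienes (formal Alder-ene reaction), which closes six-membered rings when the alkene is 1,1-disubstituted. Ring B closes 6-exo-dig with respect to the alkyne and 6-endo-trig with respect to the alkene. No new stereocentre is formed: the carbon that is epimeric in 24 becomes sp2, so both epimers converge, and the Z geometry of the exocyclic alkene follows from anti addition of carbon and hydrogen across the alkyne. The step needs proton loss towards C4a rather than C8 or C1, which should be favoured because that C–H is tertiary, aligned with the empty orbital in the fused bicycle and leads to the most substituted alkene; a non-nucleophilic solvent and a bulky phosphine should suppress skeletal rearrangement, and the peroxide and ester are inert to the soft π-acid.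

Step 17
Reactants: 25 methyl (2S)-2-[(3S,6S)-6-{(3Z)-3-[5,5-dimethyl-3,4,5,6,7,8-hexahydronaphthalen-2(1H)-ylidene]propyl}-6-methyl-1,2-dioxan-3-yl]propanoate
Product: 26 (2S)-2-[(3S,6S)-6-{(3Z)-3-[5,5-dimethyl-3,4,5,6,7,8-hexahydronaphthalen-2(1H)-ylidene]propyl}-6-methyl-1,2-dioxan-3-yl]propanoic acid (CNP0223199.2)
Conditions: LiOH·H2O, THF/MeOH/H2O, 0 °C → rt; then 1 M HCl to pH 3
Reagents that add atoms: lithium hydroxide [Li+].[OH-]
Why: Saponification with LiOH should cleave the methyl ester by acyl substitution, which is much faster than enolisation, so C2 is not epimerised and the dialkyl 1,2-dioxane and the skipped diene are left intact.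

**Compound list**

1 | 3-methylcyclohex-2-en-1-one | CC1=CC(=O)CCC1 | starting material
2 | lithium 3,3-dimethylcyclohex-1-en-1-olate | [Li+].[O-]C1=CC(C)(C)CCC1 | intermediate
3 | (±)-3,3-dimethyl-2-(prop-2-en-1-yl)cyclohexan-1-one (racemate) | C=CCC1C(=O)CCCC1(C)C | intermediate
4 | (±)-1,1-dimethyl-3-methylidene-2-(prop-2-en-1-yl)cyclohexane (racemate) | C=CCC1C(=C)CCCC1(C)C | intermediate
5 | (±)-9-[3-(2,2-dimethyl-6-methylidenecyclohexyl)propyl]-9-borabicyclo[3.3.1]nonane | C=C1CCCC(C)(C)C1CCCB1C2CCCC1CCC2 | intermediate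
6 | (±)-3-(2,2-dimethyl-6-methylidenecyclohexyl)propan-1-ol (racemate) | C=C1CCCC(C)(C)C1CCCO | intermediate
7 | (±)-3-(2,2-dimethyl-6-methylidenecyclohexyl)propanal (racemate) | C=C1CCCC(C)(C)C1CCC=O | intermediate
8 | (±)-2-(but-3-yn-1-yl)-1,1-dimethyl-3-methylidenecyclohexane (racemate) | C=C1CCCC(C)(C)C1CCC#C | intermediate
9 | (S)-(+)-linalool, (3S)-3,7-dimethylocta-1,6-dien-3-ol | C=C[C@@](C)(O)CCC=C(C)C | starting material
10 | 9-[(3R)-3-hydroxy-3,7-dimethyloct-6-en-1-yl]-9-borabicyclo[3.3.1]nonane (same spatial arrangement as 9; descriptor changes by priority only) | B1(C2CCCC1CCC2)CC[C@@](C)(O)CCC=C(C)C | intermediate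
11 | (3S)-3,7-dimethyloct-6-ene-1,3-diol | OCC[C@@](C)(O)CCC=C(C)C | intermediate
12 | (3S)-3-hydroxy-3,7-dimethyloct-6-en-1-yl 4-methylbenzenesulfonate | Cc1ccc(cc1)S(=O)(=O)OCC[C@@](C)(O)CCC=C(C)C | intermediate
13 | (2S)-2-methyl-2-(4-methylpent-3-en-1-yl)oxetane | C[C@]1(CCC=C(C)C)CCO1 | intermediate
14 | 3-[(2S)-2-methyloxetan-2-yl]propanal | C[C@]1(CCC=O)CCO1 | intermediate
15 | (3R,4R)-3-methyl-6-[(2S)-2-methyloxetan-2-yl]hex-1-en-4-ol | C=C[C@@H](C)[C@H](O)CC[C@@]1(C)CCO1 | intermediate
16 | (3R,4R)-3-methyl-6-[(2S)-2-methyloxetan-2-yl]hex-1-en-4-yl methanesulfonate | C=C[C@@H](C)[C@H](OS(C)(=O)=O)CC[C@@]1(C)CCO1 | intermediate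
17 | (3R,4R,7R)-7-hydroperoxy-9-hydroxy-3,7-dimethylnon-1-en-4-yl methanesulfonate | C=C[C@@H](C)[C@H](OS(C)(=O)=O)CC[C@@](C)(OO)CCO | intermediate
18 | 2-[(3R,6S)-6-[(2R)-but-3-en-2-yl]-3-methyl-1,2-dioxan-3-yl]ethan-1-ol | C=C[C@@H](C)[C@@H]1CC[C@](C)(CCO)OO1 | intermediate
19 | (2S)-2-[(3S,6R)-6-(2-hydroxyethyl)-6-methyl-1,2-dioxan-3-yl]propanal | O=C[C@@H](C)[C@@H]1CC[C@](C)(CCO)OO1 | intermediate
20 | (2S)-2-[(3S,6R)-6-(2-hydroxyethyl)-6-methyl-1,2-dioxan-3-yl]propanoic acid | OC(=O)[C@@H](C)[C@@H]1CC[C@](C)(CCO)OO1 | intermediate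
21 | methyl (2S)-2-[(3S,6R)-6-(2-hydroxyethyl)-6-methyl-1,2-dioxan-3-yl]propanoate | COC(=O)[C@@H](C)[C@@H]1CC[C@](C)(CCO)OO1 | intermediate
22 | methyl (2S)-2-[(3S,6R)-6-methyl-6-{2-[(trifluoromethanesulfonyl)oxy]ethyl}-1,2-dioxan-3-yl]propanoate | COC(=O)[C@@H](C)[C@@H]1CC[C@](C)(CCOS(=O)(=O)C(F)(F)F)OO1 | intermediate
23 | (±)-[4-(2,2-dimethyl-6-methylidenecyclohexyl)but-1-yn-1-yl]lithium | [Li]C#CCCC1C(=C)CCCC1(C)C | intermediate
24 | methyl (2S)-2-[(3S,6S)-6-[6-(2,2-dimethyl-6-methylidenecyclohexyl)hex-3-yn-1-yl]-6-methyl-1,2-dioxan-3-yl]propanoate (both epimers at the chain-bearing cyclohexane carbon; that centre is left undefined) | COC(=O)[C@@H](C)[C@@H]1CC[C@](C)(CCC#CCCC2C(=C)CCCC2(C)C)OO1 | intermediate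
25 | methyl (2S)-2-[(3S,6S)-6-{(3Z)-3-[5,5-dimethyl-3,4,5,6,7,8-hexahydronaphthalen-2(1H)-ylidene]propyl}-6-methyl-1,2-dioxan-3-yl]propanoate | COC(=O)[C@@H](C)[C@@H]1CC[C@](C)(CC/C=C2/CCC3=C(CCCC3(C)C)C2)OO1 | intermediate
26 | (2S)-2-[(3S,6S)-6-{(3Z)-3-[5,5-dimethyl-3,4,5,6,7,8-hexahydronaphthalen-2(1H)-ylidene]propyl}-6-methyl-1,2-dioxan-3-yl]propanoic acid | C[C@H](C(=O)O)[C@@H]1CC[C@](C)(CC/C=C2/CCC3=C(CCCC3(C)C)C2)OO1 | target

**Step count**

Total step count: 17. Longest linear sequence: 12 steps (steps 6–17, from (S)-linalool); the alkyne 8 is made in 5 steps (steps 1–5) and joins at step 15.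

**Steps most likely to fail, with fallbacks**

Step 16 (key step). The ring-fusion cation may lose a proton unselectively (towards C8 or C1 instead of C4a), or the cyclopropyl gold carbene may rearrange to conjugated dienes. The fallback traps the cation instead of deprotonating it. Setting out from enyne 24, hydroxycyclisation with the same gold catalyst in wet acetone (or PtCl2 in acetone/H2O) would add the methylidene carbon and water anti across the alkyne and alkene. This would give the cis-fused tertiary alcohol methyl (2S)-2-[(3S,6S)-6-{(3Z)-3-[8a-hydroxy-5,5-dimethyloctahydronaphthalen-2(1H)-ylidene]propyl}-6-methyl-1,2-dioxan-3-yl]propanoate F1, with the Z alkene set as before. Syn-dehydration with the Burgess reagent (benzene, 50 °C) would then come back to the route at 25, because the C4a–H is cis to the hydroxyl and its loss gives the most substituted alkene.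

Step 15. The acetylide may add to the ester, attack the O–O bond, or cause elimination of the triflate. The fallback joins the fragments without a strong base. Setting out from alcohol 21, iodination (I2, PPh3, imidazole, CH2Cl2, 0 °C, phosphine–iodine adduct pre-formed) would give methyl (2S)-2-[(3S,6R)-6-(2-iodoethyl)-6-methyl-1,2-dioxan-3-yl]propanoate F2. A Sonogashira coupling of this unactivated primary iodide with alkyne 8, catalysed by zerovalent palladium with an N-heterocyclic carbene ligand ([(π-allyl)PdCl]2, 1,3-bis(1-adamantyl)imidazolium chloride, CuI, Cs2CO3, DMF/Et2O, 45 °C), would come back to the route at 24.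

Step 11. Ionisation at the tertiary oxetane carbon may erode the stereochemical fidelity of the perhydrolysis, or lead to elimination. The fallback exchanges the roles of nucleophile and electrophile. Setting out from mesylate 16, SN2 displacement with 2-methoxypropan-2-yl hydroperoxide (CsOH, DMF, 0 °C → rt) would give, with inversion, the peroxyketal (2S)-2-{(3S,4R)-3-[(2-methoxypropan-2-yl)peroxy]-4-methylhex-5-en-1-yl}-2-methyloxetane F3. Aqueous AcOH would release the secondary hydroperoxide (2S)-2-[(3S,4R)-3-hydroperoxy-4-methylhex-5-en-1-yl]-2-methyloxetane F4. Catalytic TMSOTf (CH2Cl2, −78 °C) would then induce intramolecular 6-exo opening of the oxetane at its tertiary carbon with inversion, which comes back to the route at dioxane alcohol 18.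

**Further compounds**

F1 | step 16 | methyl (2S)-2-[(3S,6S)-6-{(3Z)-3-[8a-hydroxy-5,5-dimethyloctahydronaphthalen-2(1H)-ylidene]propyl}-6-methyl-1,2-dioxan-3-yl]propanoate (cis ring fusion, both ring-fusion series) | COC(=O)[C@@H](C)[C@@H]1CC[C@](C)(CC/C=C2/CCC3C(C)(C)CCCC3(O)C2)OO1
F2 | step 15 | methyl (2S)-2-[(3S,6R)-6-(2-iodoethyl)-6-methyl-1,2-dioxan-3-yl]propanoate | COC(=O)[C@@H](C)[C@@H]1CC[C@](C)(CCI)OO1
F3 | step 11 | (2S)-2-{(3S,4R)-3-[(2-methoxypropan-2-yl)peroxy]-4-methylhex-5-en-1-yl}-2-methyloxetane | C=C[C@@H](C)[C@@H](OOC(C)(C)OC)CC[C@@]1(C)CCO1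
F4 | step 11 | (2S)-2-[(3S,4R)-3-hydroperoxy-4-methylhex-5-en-1-yl]-2-methyloxetane | C=C[C@@H](C)[C@@H](OO)CC[C@@]1(C)CCO1
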